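**Assumption:** the SMILES describes a C2-symmetric diaryl ether in which both flavan units are (2R,3S) and both B rings carry a free 4'-OH and the bridging oxygen at C-3'. The "afzelechin" half is therefore treated as a catechin unit that has lost its 3'-oxygen, and both halves are made from (+)-catechin.

## Retrosynthetic overview

1. Target 11 ⇐ global hydrogenolysis of the octa-O-benzyl diaryl ether 10.
2. 10 ⇐ C3'''–O3' bond by visible-light nickel-catalysed coupling of phenol 7 with its own triflate 9 (key step; formally a dehydrative dimerisation of one phenol).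
3. 7 ⇐ (+)-catechin 1 by B-ring ketal protection, benzylation of 3-, 5-, 7-OH, ketal removal and mono-benzylation of the catechol.
4. No ring is built. Both chroman ring systems and all four stereocentres come intact from (+)-catechin; only the inter-flavan ether bond is made.

## Route

**Step 1**
Reactants: 1, (+)-catechin; 2, dichlorodiphenylmethane
Product: 3, 3',4'-O-(diphenylmethylene)-(+)-catechin [(2R,3S)-2-(2,2-diphenyl-1,3-benzodioxol-5-yl)chromane-3,5,7-triol]
Conditions: Ph2CCl2 (1.5 equiv), K2CO3, MeCN, rt, N2
Reagents that add atoms: dichlorodiphenylmethane, ClC(Cl)(c1ccccc1)c1ccccc1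
Why: Cyclic ketalisation; only the ortho-dihydroxy B ring can close the five-membered ketal, while any A-ring O-CPh2Cl adduct hydrolyses back on work-up; no stereocentre is touched.

**Step 2**
Reactants: 3, 3',4'-O-(diphenylmethylene)catechin; 4, benzyl bromide
Product: 5, (2R,3S)-3,5,7-tris(benzyloxy)-2-(2,2-diphenyl-1,3-benzodioxol-5-yl)chromane
Conditions: NaH (3.6 equiv), BnBr (3.5 equiv), DMF, 0 °C → rt
Reagents that add atoms: benzyl bromide, BrCc1ccccc1
Why: Williamson etherification of the two A-ring phenols and the 3-OH; with the 4'-oxygen locked in the ketal, base cannot open the pyran through a B-ring quinone methide, so C2 and C3 are retained.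

**Step 3**
Reactants: 5, tri-O-benzyl ketal
Product: 6, 3,5,7-tri-O-benzyl-(+)-catechin [4-[(2R,3S)-3,5,7-tris(benzyloxy)chroman-2-yl]benzene-1,2-diol]
Conditions: AcOH/H2O/1,4-dioxane (4:1:1), 90 °C
Reagents that add atoms: none (water supplies only H to the product; its oxygen leaves in benzophenone)
Why: Acid-catalysed ketal hydrolysis; aryl and alkyl benzyl ethers survive hot aqueous acetic acid, and the flavan has no C4 leaving group, so the stereocentres are unaffected.

**Step 4**
Reactants: 6, tri-O-benzylcatechin; 4, benzyl bromide
Product: 7, 3,5,7,4'-tetra-O-benzyl-(+)-catechin [2-(benzyloxy)-5-[(2R,3S)-3,5,7-tris(benzyloxy)chroman-2-yl]phenol], isolated by chromatography from the co-formed 3'-O-benzyl isomer, which is discarded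
Conditions: BnBr (1.0 equiv), K2CO3 (1.1 equiv), DMF, 0 °C → rt, N2; silica chromatography
Reagents that add atoms: benzyl bromide, BrCc1ccccc1
Why: Williamson mono-alkylation of a catechol; the two OH groups are electronically near-equivalent, so about half of the mono-benzylated material is 7 and it is obtained by separation (assign by NOE: OCH2Ph to H-5' in 7, to H-2' in the unwanted isomer). Benzyl ethers do not migrate, and short, cold exposure to base limits C2 epimerisation through the 4'-phenoxide.

**Step 5**
Reactants: 7, 4'-O-benzyl phenol; 8, trifluoromethanesulfonic anhydride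
Product: 9, 2-(benzyloxy)-5-[(2R,3S)-3,5,7-tris(benzyloxy)chroman-2-yl]phenyl trifluoromethanesulfonate
Conditions: Tf2O (1.2 equiv), pyridine, CH2Cl2, 0 °C (performed on about 45% of the batch of 7)
Reagents that add atoms: triflic anhydride, O=S(=O)(OS(=O)(=O)C(F)(F)F)C(F)(F)F
Why: Standard O-sulfonylation of the only free OH; this turns the 3'-oxygen of one catechin unit into the leaving group, so that ring becomes the 3'-deoxy ("afzelechin") ring.

**Step 6 (key step)**
Reactants: 7, phenol (1.2 equiv); 9, aryl triflate (1.0 equiv)
Product: 10, bis{2-(benzyloxy)-5-[(2R,3S)-3,5,7-tris(benzyloxy)chroman-2-yl]phenyl} ether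
Conditions: NiBr2·glyme (10 mol %), dtbbpy (12 mol %), fac-Ir(ppy)3 (2 mol %), K3PO4, DMA, 450 nm LEDs, 30 °C, degassed
Reagents that add atoms: none
Why: Proposed new method: excited Ir(ppy)3 reduces Ni(II) to low-valent Ni, which inserts into the C3'–OTf bond; triflate/phenoxide exchange gives (dtbbpy)Ni(Ar)(OAr'), and triplet energy transfer (or oxidation to Ni(III)) drives the C–O reductive elimination that Ni(II) cannot do thermally. Triflyl transfer between the phenoxide of 7 and 9 is degenerate and cannot scramble the partners, and the 3'-phenoxide is meta to C2 so it cannot open the pyran ring and the stereocentres stay intact. The closest known reaction type is light-driven Ni-catalysed C–O cross-coupling (aryl bromides with alcohols or carboxylic acids, electron-poor aryl halides with phenols); it has not been shown for an electron-rich ortho-alkoxy aryl triflate with a hindered ortho-alkoxy phenol.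

**Step 7**
Reactants: 10, octa-O-benzyl diaryl ether
Product: 11, catechin-(3'-O-3''')-afzelechin (target)
Conditions: H2 (1 atm), Pd(OH)2/C, THF/MeOH/H2O, rt; filter and lyophilise under Ar
Reagents that add atoms: none
Why: Global hydrogenolysis of eight benzyl ethers; the diaryl ether and the chroman C2–O1 bonds are inert under these conditions, so all four (2R,3S) centres from catechin are delivered unchanged.

## Compound list

1 | (+)-catechin, (2R,3S)-2-(3,4-dihydroxyphenyl)chromane-3,5,7-triol | Oc1cc(O)c2c(c1)O[C@H](c1ccc(O)c(O)c1)[C@@H](O)C2 | starting material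
2 | dichlorodiphenylmethane | ClC(Cl)(c1ccccc1)c1ccccc1 | starting material
3 | 3',4'-O-(diphenylmethylene)-(+)-catechin | Oc1cc(O)c2c(c1)O[C@H](c1ccc3OC(c4ccccc4)(c4ccccc4)Oc3c1)[C@@H](O)C2 | intermediate
4 | benzyl bromide | BrCc1ccccc1 | starting material
5 | (2R,3S)-3,5,7-tris(benzyloxy)-2-(2,2-diphenyl-1,3-benzodioxol-5-yl)chromane | c1ccccc1COc1cc(OCc3ccccc3)c2c(c1)O[C@H](c1ccc3OC(c4ccccc4)(c4ccccc4)Oc3c1)[C@@H](OCc1ccccc1)C2 | intermediate
6 | 3,5,7-tri-O-benzyl-(+)-catechin (free 3',4'-catechol) | c1ccccc1COc1cc(OCc3ccccc3)c2c(c1)O[C@H](c1ccc(O)c(O)c1)[C@@H](OCc1ccccc1)C2 | intermediate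
7 | 3,5,7,4'-tetra-O-benzyl-(+)-catechin (free 3'-OH) | c1ccccc1COc1cc(OCc3ccccc3)c2c(c1)O[C@H](c1ccc(OCc3ccccc3)c(O)c1)[C@@H](OCc1ccccc1)C2 | intermediate
8 | trifluoromethanesulfonic anhydride | O=S(=O)(OS(=O)(=O)C(F)(F)F)C(F)(F)F | starting material
9 | 3'-O-triflyl-3,5,7,4'-tetra-O-benzyl-(+)-catechin | c1ccccc1COc1cc(OCc3ccccc3)c2c(c1)O[C@H](c1ccc(OCc3ccccc3)c(OS(=O)(=O)C(F)(F)F)c1)[C@@H](OCc1ccccc1)C2 | intermediate
10 | bis{2-(benzyloxy)-5-[(2R,3S)-3,5,7-tris(benzyloxy)chroman-2-yl]phenyl} ether | c6ccccc6COc1cc(OCc6ccccc6)c2c(c1)O[C@H](c1ccc(OCc6ccccc6)c(Oc3cc([C@H]4Oc5cc(OCc6ccccc6)cc(OCc6ccccc6)c5C[C@@H]4OCc6ccccc6)ccc3OCc6ccccc6)c1)[C@@H](OCc6ccccc6)C2 | intermediate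
11 | catechin-(3'-O-3''')-afzelechin | Oc1cc(O)c2c(c1)O[C@H](c1ccc(O)c(Oc3cc([C@H]4Oc5cc(O)cc(O)c5C[C@@H]4O)ccc3O)c1)[C@@H](O)C2 | target

## Summary

Total step count: 7.
Longest linear sequence: 7 steps (1 → 3 → 5 → 6 → 7 → 9 → 10 → 11); the only convergence is 7 serving as both nucleophile and precursor of electrophile 9.

Three steps most likely to fail:

1. **Step 6 (proposed new light-driven Ni coupling).** The electron-rich, ortho-substituted aryl triflate may add slowly or undergo reduction to Ar–H, and the phenoxide may be oxidised instead. Fallback (known chemistry): thermal Pd-catalysed Buchwald-type C–O coupling of 9 with 7 (Pd2(dba)3, tBuXPhos, K3PO4, toluene, 100 °C). Alternatively, Miyaura borylation of 9 followed by Chan–Evans–Lam coupling with 7 (Cu(OAc)2, pyridine, air, rt).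

2. **Step 4 (regiochemistry of mono-benzylation).** The two mono-benzyl isomers form in about equal amounts and may be hard to separate, so at best about 40% of the material is usable. Fallback: differentiate through the electrophile instead. Mono-triflate 6 (PhNTf2, 1 equiv) and separate the 3'-O-triflate isomer; the unwanted 4'-O-triflate is hydrolysed back to 6 (Et4NOH, dioxane) and recycled. Benzylate the 4'-OH of the 3'-O-triflate to give 9 directly, and generate 7 from part of 9 by the same S–O hydrolysis. Only one isomerically pure compound then has to be isolated, and no material is lost to the wrong isomer.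

3. **Step 3 (acidic removal of the diphenylmethylene ketal beside benzyl ethers).** Cleavage may be sluggish, or stronger acid may start to remove or migrate A-ring benzyl groups. Fallback: avoid a covalent catechol mask. Benzylate catechin at 5- and 7-OH with the catechol held as its borate complex (borax, BnBr, K2CO3, aqueous DMF), and carry the free 3-OH through, using phenol-selective triflation with PhNTf2; the end product is the same.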